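The oxolane ring (C3a–C4–O5–C6–C6a) carries the lactone carbonyl C1 as a one-carbon branch on C6a, within reach of the oxygen on C3. Moving C1 back into that ring, between C6a and C3a, gives a 2,5-trans-disubstituted oxan-4-one. Its ring stereocentres come from a chair Prins cyclisation of an Evans syn-aldol fragment. The key step is the photochemical Wolff rearrangement of the derived 3-diazo-oxan-4-one. C3a migrates with retention, the six-membered ring contracts to the oxolane, and the ketene is trapped by the C3 hydroxyl. This closes the lactone and fixes C6a through cis fusion. The precursor is a monocyclic β-hydroxy α'-diazo ketone.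

Key step: step 8

Numbering remark: target atoms follow furo[3,4-c]furan-1-one numbering. C1 is the carbonyl, O2 the lactone oxygen, C3 the carbon bearing the 4-hydroxy-3,5-dimethoxyphenyl group, C3a a ring-fusion carbon, C4 the CH2, O5 the ether oxygen, C6 the carbon bearing the 4-hydroxy-3-methoxyphenyl group, and C6a the second ring-fusion carbon. The target is (3S,3aR,6S,6aS), with both aryl groups exo.

Assumption: the N-crotonyl oxazolidinone of step 1 is taken as a catalogue compound. If it is not, one N-acylation of (S)-4-benzyloxazolidin-2-one with crotonyl chloride precedes the route.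

Step 1
Reactants: 1 (4S)-4-benzyl-3-[(E)-but-2-enoyl]-1,3-oxazolidin-2-one; 2 4-(benzyloxy)-3,5-dimethoxybenzaldehyde
Product: 4 (4S)-4-benzyl-3-[(2S)-2-{(S)-[4-(benzyloxy)-3,5-dimethoxyphenyl](hydroxy)methyl}but-3-enoyl]-1,3-oxazolidin-2-one, via dibutylboron dienolate 3 (not isolated)
Conditions: Bu2BOTf, Et3N, CH2Cl2, −78 to 0 °C; 2, −78 to 0 °C; then H2O2, MeOH, pH 7 buffer, 0 °C
Reagents that add atoms: dibutylboron triflate, CCCCB(CCCC)OS(=O)(=O)C(F)(F)F (atoms kept only in 3)
Why: Evans syn-aldol reaction, in which the (Z)-boron dienolate reacts at its α-carbon through a closed chair transition state on the face away from the benzyl group of the (S)-auxiliary, setting the 2S,3S syn pair (later C3a and C3) and leaving the vinyl group deconjugated.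

Step 2
Reactants: 4 syn-aldol adduct
Product: 5 (4S)-4-benzyl-3-[(2S)-2-{(S)-[4-(benzyloxy)-3,5-dimethoxyphenyl][(tert-butyldimethylsilyl)oxy]methyl}but-3-enoyl]-1,3-oxazolidin-2-one
Conditions: TBSOTf, 2,6-lutidine, CH2Cl2, 0 °C
Reagents that add atoms: tert-butyldimethylsilyl triflate, CC(C)(C)[Si](C)(C)OS(=O)(=O)C(F)(F)F
Why: Silyl ether formation with a silyl triflate and a non-nucleophilic base masks the benzylic carbinol, so that only the primary hydroxyl made in step 3 can form an oxocarbenium ion in step 4, and it touches no stereocentre.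

Step 3
Reactants: 5 silylated imide
Product: 6 (2R)-2-{(S)-[4-(benzyloxy)-3,5-dimethoxyphenyl][(tert-butyldimethylsilyl)oxy]methyl}but-3-en-1-ol
Conditions: LiBH4, THF, 0 °C to rt
Reagents that add atoms: none
Why: Reductive removal of the auxiliary by hydride attack at the more electrophilic exocyclic imide carbonyl gives the primary alcohol without enolisation, so both stereocentres and the vinyl group stay as they are (the descriptor at C2 changes only through priorities).

Step 4
Reactants: 6 homoallylic alcohol; 7 4-(benzyloxy)-3-methoxybenzaldehyde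
Product: 9 (2S,4S,5S)-2-[4-(benzyloxy)-3-methoxyphenyl]-5-{(S)-[4-(benzyloxy)-3,5-dimethoxyphenyl][(tert-butyldimethylsilyl)oxy]methyl}oxan-4-ol, via oxocarbenium ion 8 (not isolated)
Conditions: O3ReOSiPh3 (5 mol %, from Re2O7 and Ph3SiOH), CH2Cl2, rt
Reagents that add atoms: none
Why: Prins cyclisation, in which the perrhenate ester catalyst condenses 6 and 7 to the (E)-oxocarbenium ion 8, which closes on the vinyl group through a chair with the aryl group and the bulky C5 side chain both equatorial, so the existing centre sets the new C2 centre 2,5-trans (later C6) and the water lost in the condensation returns equatorially at C4.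

Step 5
Reactants: 9 oxan-4-ol
Product: 10 (2S,5R)-2-[4-(benzyloxy)-3-methoxyphenyl]-5-{(S)-[4-(benzyloxy)-3,5-dimethoxyphenyl][(tert-butyldimethylsilyl)oxy]methyl}oxan-4-one
Conditions: n-Pr4NRuO4 (5 mol %), N-methylmorpholine N-oxide, 4 Å molecular sieves, CH2Cl2, rt
Reagents that add atoms: none
Why: Ley–Griffith oxidation under neutral conditions turns the secondary alcohol into the ketone, removes the C4 stereocentre that is no longer needed, and leaves the silyl and benzyl ethers and the equatorial, thermodynamically favoured C5 centre alone.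

Step 6
Reactants: 10 oxan-4-one
Product: 12 (2R,5R)-2-[4-(benzyloxy)-3-methoxyphenyl]-5-{(S)-[4-(benzyloxy)-3,5-dimethoxyphenyl][(tert-butyldimethylsilyl)oxy]methyl}-3-diazooxan-4-one, via trifluoroacetyl ketone 11 (not isolated)
Conditions: LiN(SiMe3)2, THF, −78 °C; CF3CO2CH2CF3, −78 °C; aq HCl wash; then MsN3, Et3N, H2O, MeCN, rt
Reagents that add atoms: methanesulfonyl azide, CS(=O)(=O)N=[N+]=[N-]; 2,2,2-trifluoroethyl trifluoroacetate, O=C(OCC(F)(F)F)C(F)(F)F (atoms kept only in 11)
Why: Detrifluoroacetylative diazo transfer (Regitz type), in which kinetic deprotonation occurs at the only α-methylene group (C3), Claisen-type trifluoroacetylation activates that carbon, and the sulfonyl azide delivers N2 with loss of the trifluoroacetyl group, forming no stereocentre (the C2 descriptor changes only through priorities).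

Step 7
Reactants: 12 silylated diazo ketone
Product: 13 (2R,5R)-2-[4-(benzyloxy)-3-methoxyphenyl]-5-{(S)-[4-(benzyloxy)-3,5-dimethoxyphenyl](hydroxy)methyl}-3-diazooxan-4-one
Conditions: Bu4NF, AcOH (1:1), THF, 0 °C to rt
Reagents that add atoms: none
Why: Fluoride-induced desilylation, buffered with acetic acid so that neither retro-aldol cleavage of the β-hydroxy ketone nor protonation of the diazo carbon sets in, frees the hydroxyl that has to trap the ketene.

Step 8
Reactants: 13 β-hydroxy α'-diazo ketone
Product: 15 (3S,3aR,6S,6aS)-6-[4-(benzyloxy)-3-methoxyphenyl]-3-[4-(benzyloxy)-3,5-dimethoxyphenyl]tetrahydro-1H,3H-furo[3,4-c]furan-1-one, via ketene 14 (not isolated)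
Conditions: hν (medium-pressure Hg lamp, Pyrex filter), degassed THF, 0.005 M, rt
Reagents that add atoms: none
Why: Irradiation expels N2 from the s-cis-locked diazo ketone while C5 of the oxanone migrates in concert from the carbonyl carbon C4 to the diazo carbon C3 (Wolff rearrangement), so the six-membered ring contracts to the oxolane and the former ring carbonyl becomes the exocyclic ketene carbon of 14. The closest known reaction type is the photochemical Wolff ring contraction of cyclic 2-diazo ketones, oxacyclic ones included, combined with capture of the ketene by a pendant alcohol. The oxolane is closed by the 1,2-shift itself, and the lactone by 5-exo-dig addition of the benzylic hydroxyl to the central ketene carbon followed by tautomerisation of the enol. The migrating carbon (later C3a) keeps its configuration, C6 and C3 are untouched, and the only new stereocentre, C6a, is protonated so that the two five-membered rings are cis-fused, the trans-fused alternative being too strained. The step needs rearrangement to outrun the 1,2-hydride shift from the benzylic C2–H and free-carbene O–H insertion, which the fixed s-cis geometry and metal-free direct photolysis secure. It also needs intramolecular capture to outrun ketene dimerisation, which high dilution in an aprotic solvent and the proximity of hydroxyl and ketene secure.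

Step 9
Reactants: 15 bis(benzyl ether) of the target
Product: 16 CNP0142585.1, (3S,3aR,6S,6aS)-3-(4-hydroxy-3,5-dimethoxyphenyl)-6-(4-hydroxy-3-methoxyphenyl)tetrahydro-1H,3H-furo[3,4-c]furan-1-one
Conditions: H2 (1 atm), 10% Pd/C, EtOAc, rt, stopped as soon as both benzyl groups are gone
Reagents that add atoms: none
Why: Catalytic hydrogenolysis cleaves the two unhindered primary benzyl aryl ethers much faster than the hindered secondary benzylic C–O bonds at C3 and C6, so short exposure at ambient pressure in a neutral solvent should free both phenols with all four stereocentres intact.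

Compound list
1 | (4S)-4-benzyl-3-[(E)-but-2-enoyl]-1,3-oxazolidin-2-one | C/C=C/C(=O)N1[C@@H](Cc2ccccc2)COC1=O | starting material
2 | 4-(benzyloxy)-3,5-dimethoxybenzaldehyde | COc1cc(C=O)cc(OC)c1OCc1ccccc1 | starting material
3 | (Z)-dibutylboron dienolate of 1 (not isolated) | C=C/C=C(\OB(CCCC)CCCC)N1[C@@H](Cc2ccccc2)COC1=O | intermediate
4 | syn-aldol adduct, (2S,3S) in the acyl chain, (4S) in the auxiliary | O=C(N1[C@@H](Cc2ccccc2)COC1=O)[C@H]([C@H](O)c1cc(OC)c(OCc2ccccc2)c(OC)c1)C=C | intermediate
5 | tert-butyldimethylsilyl ether of 4 | O=C(N1[C@@H](Cc2ccccc2)COC1=O)[C@H]([C@H](O[Si](C)(C)C(C)(C)C)c1cc(OC)c(OCc2ccccc2)c(OC)c1)C=C | intermediate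
6 | (2R)-2-{(S)-aryl(silyloxy)methyl}but-3-en-1-ol, aryl = 4-(benzyloxy)-3,5-dimethoxyphenyl | OC[C@H]([C@H](O[Si](C)(C)C(C)(C)C)c1cc(OC)c(OCc2ccccc2)c(OC)c1)C=C | intermediate
7 | 4-(benzyloxy)-3-methoxybenzaldehyde | COc1cc(C=O)ccc1OCc1ccccc1 | starting material
8 | (E)-oxocarbenium ion from 6 and 7 (not isolated) | COc1cc(/C=[O+]/C[C@H]([C@H](O[Si](C)(C)C(C)(C)C)c2cc(OC)c(OCc3ccccc3)c(OC)c2)C=C)ccc1OCc1ccccc1 | intermediate
9 | (2S,4S,5S)-2,4,5-all-equatorial oxan-4-ol | COc1cc([C@H]2OC[C@H]([C@H](O[Si](C)(C)C(C)(C)C)c3cc(OC)c(OCc4ccccc4)c(OC)c3)[C@@H](O)C2)ccc1OCc1ccccc1 | intermediate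
10 | (2S,5R)-2,5-trans oxan-4-one | COc1cc([C@H]2OC[C@H]([C@H](O[Si](C)(C)C(C)(C)C)c3cc(OC)c(OCc4ccccc4)c(OC)c3)C(=O)C2)ccc1OCc1ccccc1 | intermediate
11 | 3-(trifluoroacetyl) derivative of 10, C3 not defined (not isolated) | COc1cc([C@H]2OC[C@H]([C@H](O[Si](C)(C)C(C)(C)C)c3cc(OC)c(OCc4ccccc4)c(OC)c3)C(=O)C2C(=O)C(F)(F)F)ccc1OCc1ccccc1 | intermediate
12 | (2R,5R)-3-diazooxan-4-one, silyl ether | COc1cc([C@H]2OC[C@H]([C@H](O[Si](C)(C)C(C)(C)C)c3cc(OC)c(OCc4ccccc4)c(OC)c3)C(=O)C2=[N+]=[N-])ccc1OCc1ccccc1 | intermediate
13 | (2R,5R)-3-diazooxan-4-one with free (S)-carbinol | COc1cc([C@H]2OC[C@H]([C@H](O)c3cc(OC)c(OCc4ccccc4)c(OC)c3)C(=O)C2=[N+]=[N-])ccc1OCc1ccccc1 | intermediate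
14 | 3-(oxomethylidene)oxolane (ketene), three stereocentres as in 13 (not isolated) | COc1cc([C@H]2OC[C@H]([C@H](O)c3cc(OC)c(OCc4ccccc4)c(OC)c3)C2=C=O)ccc1OCc1ccccc1 | intermediate
15 | (3S,3aR,6S,6aS)-bis(benzyl ether) of the target | COc1cc([C@H]2OC[C@H]3[C@@H]2C(=O)O[C@@H]3c2cc(OC)c(OCc3ccccc3)c(OC)c2)ccc1OCc1ccccc1 | intermediate
16 | CNP0142585.1 | COc1cc([C@H]2OC[C@H]3[C@@H]2C(=O)O[C@@H]3c2cc(OC)c(O)c(OC)c2)ccc1O | target

Total step count: 9. Longest linear sequence: 9 steps (1 to 16).

Steps most likely to fail

Step 4. The acidic catalyst may ionise the electron-rich benzylic silyl ether. The strongly stabilised oxocarbenium ion may close too slowly on the unactivated vinyl group. Friedel–Crafts attack by the trialkoxyaryl ring may also intervene. The fallback sets out from 6 and separates C–O bond formation from ionisation (segment-coupling Prins cyclisation).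
- Acylation with 4-(benzyloxy)-3-methoxybenzoic acid (DCC, DMAP, CH2Cl2) gives the benzoate ester F1.
- Reductive acetylation (i-Bu2AlH, CH2Cl2, −78 °C; then Ac2O, pyridine, DMAP) gives the α-acetoxy ether F2.
- F2 ionises at low temperature (BF3·OEt2, AcOH, CH2Cl2–hexane, −78 to 0 °C) and cyclises to the 4-acetoxyoxane F3.
- Methanolysis (K2CO3, MeOH) comes back to the route at 9.

Step 8. A 1,2-hydride shift from the benzylic C2–H, O–H insertion of a free carbene, or oligomerisation of the ketene may compete with rearrangement and ring closure. The fallback sets out from 12 and traps the ketene from outside.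
- Photolysis of 12 in MeOH gives the methyl oxolane-3-carboxylate F4 as both C3 epimers.
- Buffered fluoride (Bu4NF, AcOH) frees the hydroxy ester F5, whose 3,4-cis isomer lactonises directly.
- The trans isomer is drained through ester epimerisation with catalytic DBU in toluene.
- The sequence comes back at 15.

Step 6. The lithium enolate may open the ring by retro-oxa-Michael loss of O1. Enolisation toward C5 would expel silanolate. Acylation next to the aryl-bearing carbon may be slow. The fallback sets out from 10 and avoids a metal enolate.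
- Condensation with tert-butoxybis(dimethylamino)methane (toluene, 80 °C) can occur only at the C3 methylene group and gives the enaminone F6.
- Diazo transfer with tosyl azide (CH2Cl2, rt) cleaves the aminomethylidene carbon as a formamidine and comes back at 12.

Further compounds
F1 | step 4 | (2R)-2-{(S)-aryl(silyloxy)methyl}but-3-en-1-yl 4-(benzyloxy)-3-methoxybenzoate | COc1cc(C(=O)OC[C@H]([C@H](O[Si](C)(C)C(C)(C)C)c2cc(OC)c(OCc3ccccc3)c(OC)c2)C=C)ccc1OCc1ccccc1
F2 | step 4 | α-acetoxy ether from F1, acetal carbon not defined | COc1cc(C(OC(C)=O)OC[C@H]([C@H](O[Si](C)(C)C(C)(C)C)c2cc(OC)c(OCc3ccccc3)c(OC)c2)C=C)ccc1OCc1ccccc1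
F3 | step 4 | 4-O-acetate of 9 | COc1cc([C@H]2OC[C@H]([C@H](O[Si](C)(C)C(C)(C)C)c3cc(OC)c(OCc4ccccc4)c(OC)c3)[C@@H](OC(C)=O)C2)ccc1OCc1ccccc1
F4 | step 8 | methyl 2-aryl-4-{(S)-aryl(silyloxy)methyl}oxolane-3-carboxylate, C3 not defined | COc1cc([C@H]2OC[C@H]([C@H](O[Si](C)(C)C(C)(C)C)c3cc(OC)c(OCc4ccccc4)c(OC)c3)C2C(=O)OC)ccc1OCc1ccccc1
F5 | step 8 | methyl 2-aryl-4-{(S)-aryl(hydroxy)methyl}oxolane-3-carboxylate, C3 not defined | COc1cc([C@H]2OC[C@H]([C@H](O)c3cc(OC)c(OCc4ccccc4)c(OC)c3)C2C(=O)OC)ccc1OCc1ccccc1
F6 | step 6 | 3-[(dimethylamino)methylidene] derivative of 10, alkene geometry not defined | COc1cc([C@H]2OC[C@H]([C@H](O[Si](C)(C)C(C)(C)C)c3cc(OC)c(OCc4ccccc4)c(OC)c3)C(=O)C2=CN(C)C)ccc1OCc1ccccc1
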